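The numbers in the tables come from a simulation on assumed constants; scatter was added.

A small charge of reagent, let in over the hour, has to catch substrate that is already leaving by another road.

| flask | substrate | reagent | remark | time |
|---|---|---|---|---|
| south-west | 48 mM | 43.2 mM | run made earlier |  |
| north-west | 48 mM | 60 mM | run made earlier |  |
| south | 48 mM | 95 mM | run made earlier |  |
| epsilon | 48 mM | 43.2 mM | a closed flask charged with all of it at once and left for 1.0 h | 1.0 h |
| zeta | 48 mM | 43.2 mM | one stirred flow tank at steady state, fed with the mixture as stated, mean residence time 1.0 h |  |
| beta | 48 mM (fed, over 1.00 h) | 43.2 mM | a stirred flask in which substrate is dosed at a steady rate over 1.00 h without added volume, worked up at 1.0 h | 1.0 h |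
| gamma | 48 mM | 43.2 mM (fed, over 1.00 h) | a stirred flask in which reagent is dosed at a steady rate over 1.00 h without added volume, worked up at 1.0 h | 1.0 h |

| run | time / min | target / % | substrate / % |
|---|---|---|---|
| south-west | 5.00 | 0.2 | 21.4 |
| south-west | 10.0 | 1.9 | 6.7 |
| south-west | 15.0 | 3.9 | 2.2 |
| south-west | 20.0 | 7.5 | 0.8 |
| south-west | 25.0 | 9.4 | 0.6 |
| south-west | 30.0 | 13.5 | 0.6 |
| south-west | 40.0 | 20.0 | 0 |
| north-west | 4.00 | 0.5 | 21.3 |
| north-west | 12.0 | 4.4 | 2.6 |
| north-west | 20.0 | 11.4 | 0.1 |
| north-west | 30.0 | 20.9 | 0 |
| north-west | 40.0 | 30.7 | 0 |
| north-west | 60.0 | 43.8 | 0 |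
| north-west | 80.0 | 50.7 | 0 |
| south | 10.0 | 6.4 | 1.2 |
| south | 20.0 | 20.1 | 0.3 |
| south | 30.0 | 34.8 | 0.3 |
| south | 40.0 | 47.2 | 0 |
| south | 50.0 | 57.3 | 0.1 |
| south | 60.0 | 63.5 | 0.6 |
| south | 80.0 | 69.8 | 0 |

(scatter of a reading: 0.3 percentage points)

- in percentages every species weighs as the substrate in it: one idle adduct counts as two
- for target the idle adduct is counted in
- the stated concentrations are those of everything mixed, before any reaction; amounts are the same in each set-up
- reactions considered so far: intermediate A -> intermediate B; substrate -> side product; reagent + intermediate B -> target; substrate + target <-> idle adduct; reagent + intermediate B -> intermediate C; intermediate D -> target; substrate + reagent -> intermediate A; intermediate C -> intermediate D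
- the feed brings no volume worth counting
- the earlier runs were made in a closed, stirred flask
- in an amount of target, one idle adduct counts as one target

* the set-up with the highest amount of target at the outlet or at the end, in percent of the substrate put in ("none" if the first two lie within 2 percentage points) (epsilon / zeta / beta / gamma / none)
* amount of target at the outlet or at the end, in percent of the substrate put in, epsilon
* amount of target at the outlet or at the end, in percent of the substrate put in, zeta
* amount of target at the outlet or at the end, in percent of the substrate put in, beta
* amount of target at the outlet or at the end, in percent of the substrate put in, gamma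

What removes substrate when reagent is absent? The first readings give a clue. The south-west run kept 21.4 % at 5.00 min, a mean pseudo-first-order constant of 0.308 /min. The north-west run kept 21.3 % at 4.00 min, which gives 0.387 /min.

And with no reagent? Drawing the line through both points to zero reagent leaves 0.107 /min. Its inverse I call the waiting life, the mean time substrate lasts with no reagent present: 9.34 min.

Isn't that shaky? Yes, it is a reading from two points, and reagent falls during both.

What does it say of gamma? Reagent arrives at 0.720 mM/min, and the waiting life is shorter than the dosing hour. In one waiting life the feed brings 6.72 mM against 48 mM charged, and I take that as a rough measure of the catch, 14.0 % of the substrate. It is an estimate and no bound: reagent not reacted on arrival stays in the flask and can still react.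

Is everything caught target by the end? No. The north-west run held 30.7 % at 40.0 min against 50.7 % at 80.0 min, so scaling by that ratio I put target in gamma near 8.48 %.

The forecast chose epsilon, with 27 %, 22 %, 19 % and 14 % for epsilon, zeta, beta and gamma. On gamma it differs from my figure: “starved reagent lets substrate go to side product”, with target at 14 %.

The flasks gave 28.9 % for epsilon, 17.5 % for zeta, 18.5 % for beta and 5.79 % for gamma, so epsilon stands highest.

    intermediate A → intermediate B (k = 0.00300 /s)
    substrate → side product (k = 0.00250 /s)
    reagent + intermediate B → target (k = 0.00930 /M/s)
    substrate + target ⇌ idle adduct, settled at all times (K = 50.0 /M)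
    reagent + intermediate B → intermediate C (k = 0.0580 /M/s)
    intermediate D → target (k = 0.00220 /s)
    substrate + reagent → intermediate A (k = 0.0900 /M/s)
    intermediate C → intermediate D (k = 9.30 × 10⁻⁴ /s)

Gamma ended at 5.79 %, with side product at 90.9 % after 1.00 h, so 9.14 % of the substrate got past the loss, below my estimate of 14.0 %. In beta, substrate is fed steadily and its standing amount climbs from 5.46 % at 0.500 h to 7.46 % at 1.00 h. Frozen at the end of the hour, the waiting life, shortened by the 22.0 % of reagent remaining, becomes 6.61 min, which gives 11.0 % standing against the 7.46 % found.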